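**Retrosynthetic overview**
1. Target 23 ⇐ acid removal of eight MOM groups and hydrolysis of the 4'-OMe of 21; 21 ⇐ cis-selective hydride reduction of the 4-arylflavan-3-one 20.
2. The C4–C6' interflavanyl bond of 20 ⇐ semipinacol 1,2-aryl shift (C3→C4) in carbinol 19, made from the aryllithium of bromide 16 and α-methoxy ketone 17.
3. Both partners 16 and 17 ⇐ one monomer 15 ⇐ syn-epoxide 14 ⇐ bromohydrin 13 ⇐ (2S)-flav-3-ene 12.
4. 12 ⇐ asymmetric allylic etherification of 11 ⇐ ortho-hydroxyalkylation of phenol 5 with enal 9; 5 and 9 both come from catechol 1 and acrolein dimethyl acetal 7.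
5. Ring order: the pyran ring is closed once, at the monomer stage (step 6), and serves both flavan units; no ring is formed after the coupling.

Abbreviations: MOMO = OCH2OCH3; Ar = 3,4-bis(MOMO)phenyl; chroman = 3,4-dihydro-2H-chromene with flavan numbering (primes for the lower unit).
Assumption: the 4-O-methyl group introduced in step 8 is treated as a temporary protecting group, and organometallic species formed in the flask are numbered as intermediates.

**Route**

Step 1
Reactants: 1 catechol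
Product: 2 1,2-bis(MOMO)benzene
Conditions: MOMCl, i-Pr2NEt, CH2Cl2, 0 °C → rt
Reagents that add atoms: chloromethyl methyl ether, COCCl
Why: Williamson-type O-alkylation masks both phenols as MOM ethers, which later direct the lithiation and come off under mild acid.

Step 2
Reactants: 2 1,2-bis(MOMO)benzene
Product: 5 2,3-bis(MOMO)phenol, via aryllithium 3 (not isolated), via lithium aryltrimethoxyborate 4 (not isolated)
Conditions: n-BuLi, TMEDA, THF, 0 °C; B(OMe)3, −78 °C → rt; 30% H2O2, 0 °C → rt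
Reagents that add atoms: hydrogen peroxide, OO
Why: Directed ortho-metalation next to OMOM, borylation and peroxide oxidation of the C–B bond install the third oxygen of the A-ring at the only position the directing groups allow.

Step 3
Reactants: 2 1,2-bis(MOMO)benzene
Product: 6 4-bromo-1,2-bis(MOMO)benzene
Conditions: NBS, MeCN, 0 °C → rt
Reagents that add atoms: N-bromosuccinimide, O=C1CCC(=O)N1Br
Why: Electrophilic aromatic bromination goes para to an OMOM group, the B-ring attachment position.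

Step 4
Reactants: 6 4-bromo-1,2-bis(MOMO)benzene; 7 acrolein dimethyl acetal
Product: 9 (E)-3-Ar-prop-2-enal, via enal dimethyl acetal 8 (not isolated)
Conditions: Pd(OAc)2 (3 mol %), n-Bu4NOAc, K2CO3, KCl, DMF, 90 °C; then PPTS (cat.), acetone–H2O, rt
Reagents that add atoms: water, O
Why: A ligand-free Heck reaction arylates the terminal alkene carbon and gives the (E)-alkene, and mild hydrolysis of the conjugated acetal frees the enal without touching the MOM ethers.

Step 5
Reactants: 5 2,3-bis(MOMO)phenol; 9 (E)-3-Ar-prop-2-enal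
Product: 11 rac-(E)-1-[2-hydroxy-3,4-bis(MOMO)phenyl]-3-Ar-prop-2-en-1-ol, via magnesium phenoxide 10 (not isolated)
Conditions: EtMgBr, Et2O, 0 °C; then 9, toluene, 0 °C → rt; aq. NH4Cl
Reagents that add atoms: none
Why: Chelation-controlled ortho-specific hydroxyalkylation of a bromomagnesium phenoxide (1,2-addition through a six-membered Mg chelate) makes the C4–C4a bond at the only free ortho position; the carbinol centre is racemic and is erased in step 6.

Step 6
Reactants: 11 rac-(E)-1-[2-hydroxy-3,4-bis(MOMO)phenyl]-3-Ar-prop-2-en-1-ol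
Product: 12 (2S)-2-Ar-7,8-bis(MOMO)-2H-chromene
Conditions: chiral BINOL-derived N-triflylphosphoramide (5 mol %), 4 Å MS, toluene, −78 → −40 °C
Reagents that add atoms: none
Why: Chiral Brønsted acid-catalysed intramolecular allylic etherification ionises the carbinol to a 1,3-diarylallyl cation paired with the chiral anion, and the phenol oxygen closes the pyran ring on one face to set C2 (catalyst enantiomer chosen for 2S, which is the 2α-aryl arrangement of the target).

Step 7
Reactants: 12 (2S)-2-Ar-7,8-bis(MOMO)-2H-chromene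
Product: 13 (2R,3S,4R)-3-bromo-2-Ar-7,8-bis(MOMO)chroman-4-ol
Conditions: NBS, THF–H2O (4:1), 0 °C
Reagents that add atoms: N-bromosuccinimide, O=C1CCC(=O)N1Br; water, O
Why: Bromohydrin formation adds Br+ to C3 on the face anti to the 2-aryl group and water to the benzylic C4 cation anti to bromine, setting 3β-Br and 4α-OH.

Step 8
Reactants: 13 (2R,3S,4R)-3-bromo-2-Ar-7,8-bis(MOMO)chroman-4-ol
Product: 15 (2R,3R,4S)-4-methoxy-2-Ar-7,8-bis(MOMO)chroman-3-ol, via syn-epoxide 14 (not isolated)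
Conditions: K2CO3, MeOH, 0 °C; then PPTS (20 mol %), MeOH, −20 °C
Reagents that add atoms: methanol, CO
Why: Intramolecular SN2 closure inverts C3 and puts the epoxide oxygen cis to the 2-aryl group, and acid-catalysed trans-diaxial methanolysis at benzylic C4 then gives the 2,3-cis-3,4-trans pattern (3α-OH, 4β-OMe).

Step 9
Reactants: 15 (2R,3R,4S)-4-methoxy-2-Ar-7,8-bis(MOMO)chroman-3-ol
Product: 16 (2R,3R,4S)-6-bromo-4-methoxy-2-Ar-7,8-bis(MOMO)chroman-3-ol
Conditions: NBS, MeCN, −20 → 0 °C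
Reagents that add atoms: N-bromosuccinimide, O=C1CCC(=O)N1Br
Why: Electrophilic aromatic bromination takes C6, the most activated carbon (ortho to the 7-OMOM, para to the ring oxygen) of the more electron-rich A-ring; no stereocentre is affected.

Step 10
Reactants: 15 (2R,3R,4S)-4-methoxy-2-Ar-7,8-bis(MOMO)chroman-3-ol
Product: 17 (2R,4S)-4-methoxy-2-Ar-7,8-bis(MOMO)chroman-3-one
Conditions: Dess–Martin periodinane, pyridine, CH2Cl2, 0 °C
Reagents that add atoms: none
Why: Buffered Dess–Martin oxidation gives the α-methoxy ketone without acid that would epimerise C2 or ionise the C4 ether.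

Step 11
Reactants: 16 (2R,3R,4S)-6-bromo-4-methoxy-2-Ar-7,8-bis(MOMO)chroman-3-ol; 17 (2R,4S)-4-methoxy-2-Ar-7,8-bis(MOMO)chroman-3-one
Product: 20 (2R,4S)-2-Ar-4-[(2R,3R,4S)-2-Ar-3-hydroxy-4-methoxy-7,8-bis(MOMO)chroman-6-yl]-7,8-bis(MOMO)chroman-3-one, via dilithio species 18 (not isolated), via dilithium dialkoxide 19 (not isolated)
Conditions: 16, t-BuLi (3.1 equiv), THF, −78 °C; then 17, −78 °C; then MgBr2·OEt2, −78 → 0 °C; aq. NH4Cl
Reagents that add atoms: none
Why: Proposed new method: the aryllithium from 16 adds to the C3 carbonyl of 17 on the α-face, anti to the axial 4β-OMe (polar Felkin–Anh, axial attack), so in 19 the new C3–aryl bond is trans-diaxial to C4–OMe; Mg(II) chelated between the cis C3–O⁻ and C4–OMe then pulls off methoxide while the alkoxide pushes the electron-rich aryl from C3 to C4 with inversion (semipinacol 1,2-aryl shift through a phenonium-like transition state), which forges the C4–C6' interflavanyl bond, places the new aryl cis to the 2-aryl group and regenerates the C3 ketone, whereas the lower unit is spared because its 3'-O⁻ and 4'-OMe are trans-diaxial and cannot chelate; the closest known reaction types are the rearrangement of halohydrin magnesium alkoxides from α-halo ketones and Grignard reagents and the organoaluminium-promoted pinacol-type 1,2-shift of β-sulfonyloxy alcohols, neither shown with a benzylic ether leaving group or for an interflavanyl bond.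

Step 12
Reactants: 20 (2R,4S)-2-Ar-4-[(2R,3R,4S)-2-Ar-3-hydroxy-4-methoxy-7,8-bis(MOMO)chroman-6-yl]-7,8-bis(MOMO)chroman-3-one
Product: 21 (2R,3R,4S)-2-Ar-4-[(2R,3R,4S)-2-Ar-3-hydroxy-4-methoxy-7,8-bis(MOMO)chroman-6-yl]-7,8-bis(MOMO)chroman-3-ol
Conditions: L-Selectride (2.5 equiv), THF, −78 °C; aq. NH4Cl
Reagents that add atoms: none
Why: The bulky hydride attacks the C3 ketone equatorially from the face opposite the two equatorial aryl groups at C2 and C4, giving the axial 3-OH and the all-cis upper unit (L-Selectride reduction of a flavan-3-one to the 2,3-cis alcohol).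

Step 13
Reactants: 21 (2R,3R,4S)-2-Ar-4-[(2R,3R,4S)-2-Ar-3-hydroxy-4-methoxy-7,8-bis(MOMO)chroman-6-yl]-7,8-bis(MOMO)chroman-3-ol
Product: 23 (2R,3R,4R)-2-(3,4-dihydroxyphenyl)-4-[(2R,3R,4S)-2-(3,4-dihydroxyphenyl)-3,4,7,8-tetrahydroxychroman-6-yl]chroman-3,7,8-triol, via octaphenol 4'-methyl ether 22 (not isolated)
Conditions: 0.5 M HCl in MeOH, 40 °C; evaporate; then 0.05 M aq. HCl–THF (4:1), 1 mM, rt, argon; Sephadex LH-20
Reagents that add atoms: water, O
Why: Acid transacetalisation removes the eight MOM groups as dimethoxymethane, and SN1 hydrolysis of the benzylic 4'-OMe then lets water add to the C4' cation trans to the axial 3'-OH, so the 3,4-trans (4'S) alcohol is kept; the C–C interflavanyl bond of this 5-deoxy system is acid-stable.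

**Compound list**
1 | catechol | Oc1ccccc1O | starting material
2 | 1,2-bis(MOMO)benzene | COCOc1ccccc1OCOC | intermediate
3 | [2,3-bis(MOMO)phenyl]lithium | COCOc1cccc([Li])c1OCOC | intermediate
4 | lithium trimethoxy[2,3-bis(MOMO)phenyl]borate | [Li+].COCOc1cccc([B-](OC)(OC)OC)c1OCOC | intermediate
5 | 2,3-bis(MOMO)phenol | COCOc1cccc(O)c1OCOC | intermediate
6 | 4-bromo-1,2-bis(MOMO)benzene | COCOc1ccc(Br)cc1OCOC | intermediate
7 | acrolein dimethyl acetal (3,3-dimethoxyprop-1-ene) | C=CC(OC)OC | starting material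
8 | (E)-4-(3,3-dimethoxyprop-1-enyl)-1,2-bis(MOMO)benzene | COCOc1ccc(/C=C/C(OC)OC)cc1OCOC | intermediate
9 | (E)-3-Ar-prop-2-enal | COCOc1ccc(/C=C/C=O)cc1OCOC | intermediate
10 | bromomagnesium 2,3-bis(MOMO)phenoxide | COCOc1cccc(O[Mg]Br)c1OCOC | intermediate
11 | rac-(E)-1-[2-hydroxy-3,4-bis(MOMO)phenyl]-3-Ar-prop-2-en-1-ol | COCOc1ccc(/C=C/C(O)c2ccc(OCOC)c(OCOC)c2O)cc1OCOC | intermediate
12 | (2S)-2-Ar-7,8-bis(MOMO)-2H-chromene (2α-aryl; S only because C3 is sp2) | COCOc1ccc([C@H]2Oc3c(ccc(OCOC)c3OCOC)C=C2)cc1OCOC | intermediate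
13 | (2R,3S,4R)-3-bromo-2-Ar-7,8-bis(MOMO)chroman-4-ol (Br trans to aryl and to OH) | COCOc1ccc([C@H]2Oc3c(ccc(OCOC)c3OCOC)[C@@H](O)[C@@H]2Br)cc1OCOC | intermediate
14 | (2R,3R,4R)-3,4-epoxy-2-Ar-7,8-bis(MOMO)chromane (oxirane cis to the 2-aryl group) | COCOc1ccc([C@H]2Oc3c(ccc(OCOC)c3OCOC)[C@H]4O[C@@H]24)cc1OCOC | intermediate
15 | (2R,3R,4S)-4-methoxy-2-Ar-7,8-bis(MOMO)chroman-3-ol (2,3-cis-3,4-trans) | COCOc1ccc([C@H]2Oc3c(ccc(OCOC)c3OCOC)[C@H](OC)[C@H]2O)cc1OCOC | intermediate
16 | (2R,3R,4S)-6-bromo-4-methoxy-2-Ar-7,8-bis(MOMO)chroman-3-ol | COCOc1ccc([C@H]2Oc3c(cc(Br)c(OCOC)c3OCOC)[C@H](OC)[C@H]2O)cc1OCOC | intermediate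
17 | (2R,4S)-4-methoxy-2-Ar-7,8-bis(MOMO)chroman-3-one | COCOc1ccc([C@H]2Oc3c(ccc(OCOC)c3OCOC)[C@H](OC)C2=O)cc1OCOC | intermediate
18 | 6-lithio 3-O-lithium alkoxide of 16 | COCOc1ccc([C@H]2Oc3c(cc([Li])c(OCOC)c3OCOC)[C@H](OC)[C@H]2O[Li])cc1OCOC | intermediate
19 | dilithium dialkoxide of (2R,3S,4S)-2-Ar-3-[(2R,3R,4S)-2-Ar-3-hydroxy-4-methoxy-7,8-bis(MOMO)chroman-6-yl]-4-methoxy-7,8-bis(MOMO)chroman-3-ol (3-aryl α, trans-diaxial to 4-OMe) | COCOc1ccc([C@H]2Oc3c(ccc(OCOC)c3OCOC)[C@H](OC)[C@@]2(O[Li])c2cc3c(c(OCOC)c2OCOC)O[C@H](c2ccc(OCOC)c(OCOC)c2)[C@H](O[Li])[C@H]3OC)cc1OCOC | intermediate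
20 | (2R,4S)-2-Ar-4-[(2R,3R,4S)-2-Ar-3-hydroxy-4-methoxy-7,8-bis(MOMO)chroman-6-yl]-7,8-bis(MOMO)chroman-3-one (2,4-cis) | COCOc1ccc([C@H]2Oc3c(ccc(OCOC)c3OCOC)[C@@H](c3cc4c(c(OCOC)c3OCOC)O[C@H](c3ccc(OCOC)c(OCOC)c3)[C@H](O)[C@H]4OC)C2=O)cc1OCOC | intermediate
21 | (2R,3R,4S)-2-Ar-4-[(2R,3R,4S)-2-Ar-3-hydroxy-4-methoxy-7,8-bis(MOMO)chroman-6-yl]-7,8-bis(MOMO)chroman-3-ol (upper unit all-cis; 4S here is the same spatial arrangement as 4R in 23) | COCOc1ccc([C@H]2Oc3c(ccc(OCOC)c3OCOC)[C@@H](c3cc4c(c(OCOC)c3OCOC)O[C@H](c3ccc(OCOC)c(OCOC)c3)[C@H](O)[C@H]4OC)[C@H]2O)cc1OCOC | intermediate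
22 | (2R,3R,4R)-2-(3,4-dihydroxyphenyl)-4-[(2R,3R,4S)-2-(3,4-dihydroxyphenyl)-3,7,8-trihydroxy-4-methoxychroman-6-yl]chroman-3,7,8-triol | Oc1ccc([C@H]2Oc3c(ccc(O)c3O)[C@@H](c3cc4c(c(O)c3O)O[C@H](c3ccc(O)c(O)c3)[C@H](O)[C@H]4OC)[C@H]2O)cc1O | intermediate
23 | (2R,3R,4R)-2-(3,4-dihydroxyphenyl)-4-[(2R,3R,4S)-2-(3,4-dihydroxyphenyl)-3,4,7,8-tetrahydroxychroman-6-yl]chroman-3,7,8-triol (CNP0143773.1) | Oc1ccc([C@H]2Oc3c(ccc(O)c3O)[C@@H](c3cc4c(c(O)c3O)O[C@H](c3ccc(O)c(O)c3)[C@H](O)[C@H]4O)[C@H]2O)cc1O | target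

**Step count and risks**
Total: 13 steps. Longest linear sequence: 11 steps (1, 3, 4, 5, 6, 7, 8, 9, 11, 12, 13).

The three steps most likely to fail:

Step 11 (the new semipinacol coupling). Ketone 17 may enolise instead of adding the aryllithium, or a ring bond may migrate instead of the aryl group. The fallback sets out from 12 and 16 and comes back at 20. Hydroboration–oxidation of chromene 12 (BH3·SMe2, then NaOH/H2O2; boron adds to C3 anti to the aryl group) gives the 2,3-trans alcohol (2R,3S)-2-Ar-7,8-bis(MOMO)chroman-3-ol F2. Dess–Martin oxidation gives (2R)-2-Ar-7,8-bis(MOMO)chroman-3-one F3. Palladium-catalysed ketone α-arylation of F3 at its benzylic C4 methylene with bromide 16 (Pd2(dba)3, XPhos, NaOt-Bu, toluene, 60 °C) then gives 20, which continues with step 12.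

Step 6 (enantioselective ring closure). The very stabilised 1,3-diarylallyl cation may give low ee, or the product may racemise under the acid. The fallback sets out from 11 and comes back at 12. Heating 11 in toluene over silica gel at 80 °C (dehydration to the o-quinone methide and 6π-oxa-electrocyclisation) gives the racemic chromene rac-2-Ar-7,8-bis(MOMO)-2H-chromene F1. Preparative chiral SFC on an amylose-based phase resolves it, and the (2S)-enantiomer 12 is carried on.

Step 13 (global unmasking). Under protic acid the C4' cation may be trapped by another molecule, or formaldehyde equivalents may bridge the electron-rich rings. The fallback sets out from 21 and comes back at 23. ZnBr2 and n-PrSH in CH2Cl2 at 0 °C remove all eight MOM groups (the CH2 unit leaves as the dithioacetal) and exchange the 4'-OMe for a 4'β-propylsulfanyl group by thiolysis, giving the thioether (2R,3R,4R)-2-(3,4-dihydroxyphenyl)-4-[(2R,3S,4S)-2-(3,4-dihydroxyphenyl)-3,7,8-trihydroxy-4-(propylsulfanyl)chroman-6-yl]chroman-3,7,8-triol F4. AgBF4 in THF–water at 0 °C then ionises the C4'–S bond, and water adds trans to the 3'-OH to give 23.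

**Further compounds**
F1 | step 6 | rac-2-Ar-7,8-bis(MOMO)-2H-chromene | COCOc1ccc(C2Oc3c(ccc(OCOC)c3OCOC)C=C2)cc1OCOC
F2 | step 11 | (2R,3S)-2-Ar-7,8-bis(MOMO)chroman-3-ol | COCOc1ccc([C@H]2Oc3c(ccc(OCOC)c3OCOC)C[C@@H]2O)cc1OCOC
F3 | step 11 | (2R)-2-Ar-7,8-bis(MOMO)chroman-3-one | COCOc1ccc([C@H]2Oc3c(ccc(OCOC)c3OCOC)CC2=O)cc1OCOC
F4 | step 13 | (2R,3R,4R)-2-(3,4-dihydroxyphenyl)-4-[(2R,3S,4S)-2-(3,4-dihydroxyphenyl)-3,7,8-trihydroxy-4-(propylsulfanyl)chroman-6-yl]chroman-3,7,8-triol | Oc1ccc([C@H]2Oc3c(ccc(O)c3O)[C@@H](c3cc4c(c(O)c3O)O[C@H](c3ccc(O)c(O)c3)[C@H](O)[C@H]4SCCC)[C@H]2O)cc1O
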